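**Plan**

- Retrosynthesis: the C3–CH2OH oxygen is removed first (hydroboration of an exocyclic C3=CH2). The ring bonds O1–C2 and C2–C3 are then cut together, releasing 3,4,5-trimethoxybenzaldehyde (its carbonyl carbon is C2) and an open-chain C5–C4–C3 alcohol whose alkene carbon C3 carries Me3Sn. The C3–Sn bond leads back to a terminal alkyne, the alkyne to one CH2OH arm of 2-(2,4,5-trimethoxybenzyl)propane-1,3-diol, and the diol to 2,4,5-trimethoxybenzaldehyde and diethyl malonate.
- Enabling feature: in the tetrahydrofuran O1–C2–C3–C4–C5 the aryl-bearing C2 is bonded to the ring oxygen and to C3 at once, so it has the pattern of an aldehyde carbon. C3, whose only branch is CH2OH, can be carried as an sp2 ring carbon with an exocyclic CH2 between C2 and C4. An oxocarbenium ion built on O1 can therefore close onto C3 with ipso loss of a metal.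
- Forward order: the chain is assembled and reduced (steps 1–3), desymmetrised (step 4), one arm is turned into the alkyne and stannylated (steps 5–8), the only ring closes in step 9, and hydroboration finishes (step 10).
- Stereochemistry: C4 comes from lipase desymmetrisation of the prochiral diol. C2 is set by C4 in the ring closure (2,4-cis). C3 is set last by hydroboration on the face away from both neighbours, giving the all-cis (2R,3R,4R) array.

Key step: step 9

Assumption: the lipase acetylates the pro-R hydroxymethyl group of the prochiral diol, as lipases of this family do with other 2-arylmethylpropane-1,3-diols; the hydrolytic mode on the diacetate gives the antipodal monoacetate.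

**Route**

Step 1
Reactants: 1 2,4,5-trimethoxybenzaldehyde; 2 diethyl malonate
Product: 3 diethyl 2-(2,4,5-trimethoxybenzylidene)malonate
Conditions: piperidine (0.1 equiv), AcOH (0.1 equiv), toluene, reflux, Dean–Stark
Reagents that add atoms: none
Why: Knoevenagel condensation, in which piperidinium acetate catalyses aldol addition and dehydration and azeotropic removal of water should carry the electron-rich aldehyde to full conversion.

Step 2
Reactants: 3 diethyl 2-(2,4,5-trimethoxybenzylidene)malonate
Product: 4 diethyl 2-(2,4,5-trimethoxybenzyl)malonate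
Conditions: H2 (1 atm), 10% Pd/C, EtOAc, rt
Reagents that add atoms: none
Why: Catalytic hydrogenation over Pd/C saturates the electron-poor benzylidene C=C bond while esters and aryl ethers are inert.

Step 3
Reactants: 4 diethyl 2-(2,4,5-trimethoxybenzyl)malonate
Product: 5 2-(2,4,5-trimethoxybenzyl)propane-1,3-diol
Conditions: LiAlH4 (2.5 equiv), THF, 0 °C → reflux; H2O, aq NaOH
Reagents that add atoms: none
Why: LiAlH4 reduction of both ester groups of a monosubstituted malonate is the standard entry to 2-benzylpropane-1,3-diols, and excess hydride at reflux should overcome partial enolisation.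

Step 4
Reactants: 5 2-(2,4,5-trimethoxybenzyl)propane-1,3-diol
Product: 6 (R)-3-hydroxy-2-(2,4,5-trimethoxybenzyl)propyl acetate
Conditions: lipase PS (Burkholderia cepacia lipase), vinyl acetate (3 equiv), i-Pr2O, 25 °C
Reagents that add atoms: vinyl acetate, CC(=O)OC=C
Why: Lipase-catalysed desymmetrising transesterification with vinyl acetate as irreversible acyl donor should acetylate the pro-R hydroxymethyl group, which fixes the stereocentre that becomes C4 of the target.

Step 5
Reactants: 6 (R)-3-hydroxy-2-(2,4,5-trimethoxybenzyl)propyl acetate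
Product: 7 (S)-2-formyl-3-(2,4,5-trimethoxyphenyl)propyl acetate
Conditions: Dess–Martin periodinane (1.2 equiv), CH2Cl2, 0 °C → rt; crude product used at once
Reagents that add atoms: none
Why: Dess–Martin oxidation stops at the aldehyde under non-basic conditions, so the β-acetoxy group should not be eliminated and the α-stereocentre should be kept if the aldehyde is not chromatographed.

Step 6
Reactants: 7 (S)-2-formyl-3-(2,4,5-trimethoxyphenyl)propyl acetate
Product: 8 (R)-4,4-dibromo-2-(2,4,5-trimethoxybenzyl)but-3-en-1-yl acetate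
Conditions: CBr4 (2 equiv), PPh3 (2 equiv), Zn (2 equiv), CH2Cl2, rt; then 7, 0 °C → rt
Reagents that add atoms: carbon tetrabromide, BrC(Br)(Br)Br
Why: Ramirez dibromo-olefination (first stage of the Corey–Fuchs sequence) with the zinc-generated ylide Ph3P=CBr2 is a non-basic Wittig reaction that should leave the acetate and the adjacent stereocentre untouched.

Step 7
Reactants: 8 (R)-4,4-dibromo-2-(2,4,5-trimethoxybenzyl)but-3-en-1-yl acetate
Product: 9 (R)-2-(2,4,5-trimethoxybenzyl)but-3-yn-1-ol
Conditions: n-BuLi (4.5 equiv), THF, −78 → −20 °C; MeOH, aq NH4Cl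
Reagents that add atoms: none
Why: Second stage of the Corey–Fuchs sequence, in which Br/Li exchange and Fritsch–Buttenberg–Wiechell rearrangement turn the dibromoalkene into the alkyne while two further equivalents of n-BuLi add to the acetate carbonyl and free the hydroxyl group, so alkyne formation and deprotection should occur together without touching the stereocentre.

Step 8
Reactants: 9 (R)-2-(2,4,5-trimethoxybenzyl)but-3-yn-1-ol
Product: 10 (S)-2-(2,4,5-trimethoxybenzyl)-3-(trimethylstannyl)but-3-en-1-ol
Conditions: Me3SnSnMe3 (2.5 equiv), MeLi (2.5 equiv), THF, −20 °C; CuBr·SMe2 (2.5 equiv), −78 → −63 °C; then 9, MeOH (60 equiv), −63 °C → rt; NH4Cl/NH4OH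
Reagents that add atoms: hexamethyldistannane, C[Sn](C)(C)[Sn](C)(C)C (delivered as Me3SnCu·SMe2 made in the flask)
Why: Stannylcupration, in which syn addition of the Sn–Cu bond across the terminal alkyne places tin on the internal carbon and MeOH protonates the C–Cu bond at low temperature before the addition can revert, should give the 2-stannyl-1-alkene and tolerates the free hydroxyl group.

Step 9
Reactants: 10 (S)-2-(2,4,5-trimethoxybenzyl)-3-(trimethylstannyl)but-3-en-1-ol; 11 3,4,5-trimethoxybenzaldehyde
Product: 14 (2R,4R)-3-methylene-2-(3,4,5-trimethoxyphenyl)-4-(2,4,5-trimethoxybenzyl)tetrahydrofuran, via silyl ether 12 (not isolated), via oxocarbenium triflate 13 (not isolated)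
Conditions: (Me3Si)2NH (0.7 equiv), Me3SiOTf (1 mol %), CH2Cl2, rt, evaporate; then 11 (1.2 equiv), 2,6-di-tert-butyl-4-methylpyridine (0.3 equiv), Me3SiOTf (1.1 equiv), CH2Cl2, −78 °C; Et3N, aq NaHCO3
Reagents that add atoms: none
Why: Proposed new method: Me3SiOTf condenses silyl ether 12 with aldehyde 11 to the E-oxocarbenium ion 13, the tin-bearing alkene carbon C3 attacks the cationic carbon (ipso attack) while the charge that grows on the terminal CH2 is borne by the β C–Sn bond, and loss of Me3Sn+ to triflate leaves the exocyclic methylene, so that O1–C2 and C2–C3 form and the ring closes in one operation. The closest known reactions are Prins-type cyclisations of acetals and oxocarbenium ions terminated by vinylsilanes, which give 3-alkylidenetetrahydrofurans in this ipso mode when the alkene terminus is substituted, together with the ipso proto- and halodestannylation of 2-stannyl-1-alkenes. The tetrahydrofuran closes 5-exo-trig with respect to the alkene and 5-endo with respect to the C=O+ bond. The new C2 centre is controlled by the C4 centre, because in the envelope transition state of the E-oxocarbenium ion the C4 benzyl and C2 aryl groups both lie pseudo-equatorial, which gives the 2,4-cis ring. The step needs ipso regiochemistry against the six-ring Prins mode through the CH2 terminus and 2,4-cis selectivity; tin is placed on C3 instead of silicon because a 2-silyl-1-alkene is attacked at CH2 like a plain alkene whereas a 2-stannyl-1-alkene reacts at the metal-bearing carbon, and the aprotic silyl ether protocol with a hindered pyridine should keep the stannane from protodestannylation.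

Step 10
Reactants: 14 (2R,4R)-3-methylene-2-(3,4,5-trimethoxyphenyl)-4-(2,4,5-trimethoxybenzyl)tetrahydrofuran
Product: 16 [(2R,3R,4R)-2-(3,4,5-trimethoxyphenyl)-4-(2,4,5-trimethoxybenzyl)tetrahydrofuran-3-yl]methanol, via alkylborane 15 (not isolated)
Conditions: 9-BBN (2 equiv), THF, 0 °C → rt; then NaOH (3 M), 30% H2O2, 0 °C → rt
Reagents that add atoms: hydrogen peroxide, OO
Why: Hydroboration–oxidation, in which 9-BBN adds anti-Markovnikov to the 1,1-disubstituted alkene from the face opposite the cis C2 aryl and C4 benzyl groups, so that hydrogen enters C3 anti to them and the boron-bearing CH2, oxidised with retention, ends cis to both, should give the all-cis (2R,3R,4R) target.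

**Compound list**

1 | 2,4,5-trimethoxybenzaldehyde | COc1cc(OC)c(OC)cc1C=O | starting material
2 | diethyl malonate | CCOC(=O)CC(=O)OCC | starting material
3 | diethyl 2-(2,4,5-trimethoxybenzylidene)malonate | COc1cc(OC)c(OC)cc1C=C(C(=O)OCC)C(=O)OCC | intermediate
4 | diethyl 2-(2,4,5-trimethoxybenzyl)malonate | COc1cc(OC)c(OC)cc1CC(C(=O)OCC)C(=O)OCC | intermediate
5 | 2-(2,4,5-trimethoxybenzyl)propane-1,3-diol | COc1cc(OC)c(OC)cc1CC(CO)CO | intermediate
6 | (R)-3-hydroxy-2-(2,4,5-trimethoxybenzyl)propyl acetate | COc1cc(OC)c(OC)cc1C[C@H](CO)COC(C)=O | intermediate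
7 | (S)-2-formyl-3-(2,4,5-trimethoxyphenyl)propyl acetate | COc1cc(OC)c(OC)cc1C[C@H](C=O)COC(C)=O | intermediate
8 | (R)-4,4-dibromo-2-(2,4,5-trimethoxybenzyl)but-3-en-1-yl acetate | COc1cc(OC)c(OC)cc1C[C@H](C=C(Br)Br)COC(C)=O | intermediate
9 | (R)-2-(2,4,5-trimethoxybenzyl)but-3-yn-1-ol | COc1cc(OC)c(OC)cc1C[C@H](C#C)CO | intermediate
10 | (S)-2-(2,4,5-trimethoxybenzyl)-3-(trimethylstannyl)but-3-en-1-ol | COc1cc(OC)c(OC)cc1C[C@H](C(=C)[Sn](C)(C)C)CO | intermediate
11 | 3,4,5-trimethoxybenzaldehyde | COc1cc(C=O)cc(OC)c1OC | starting material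
12 | (S)-trimethyl{[2-(2,4,5-trimethoxybenzyl)-3-(trimethylstannyl)but-3-en-1-yl]oxy}silane | COc1cc(OC)c(OC)cc1C[C@H](C(=C)[Sn](C)(C)C)CO[Si](C)(C)C | intermediate (not isolated)
13 | E-oxocarbenium triflate from 12 and 11, (3,4,5-trimethoxyphenyl)CH=O+–CH2–CH(CH2Ar)–C(SnMe3)=CH2 with TfO−, (S) at the benzyl-bearing carbon | COc1cc(OC)c(OC)cc1C[C@H](C(=C)[Sn](C)(C)C)C/[O+]=C/c1cc(OC)c(OC)c(OC)c1.[O-]S(=O)(=O)C(F)(F)F | intermediate (not isolated)
14 | (2R,4R)-3-methylene-2-(3,4,5-trimethoxyphenyl)-4-(2,4,5-trimethoxybenzyl)tetrahydrofuran (2,4-cis) | COc1cc(OC)c(OC)cc1C[C@H]1CO[C@@H](c2cc(OC)c(OC)c(OC)c2)C1=C | intermediate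
15 | 9-{[all-cis-2-(3,4,5-trimethoxyphenyl)-4-(2,4,5-trimethoxybenzyl)tetrahydrofuran-3-yl]methyl}-9-borabicyclo[3.3.1]nonane, ring configuration as in 16 | COc1cc(OC)c(OC)cc1C[C@H]1CO[C@@H](c2cc(OC)c(OC)c(OC)c2)[C@H]1CB1C2CCCC1CCC2 | intermediate (not isolated)
16 | [(2R,3R,4R)-2-(3,4,5-trimethoxyphenyl)-4-(2,4,5-trimethoxybenzyl)tetrahydrofuran-3-yl]methanol | COc1cc(OC)c(OC)cc1C[C@H]1CO[C@@H](c2cc(OC)c(OC)c(OC)c2)[C@H]1CO | target

**Step count**

Total: 10 steps. Longest linear sequence: 10 steps (1 to 16; aldehyde 11 enters in step 9).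

**Steps most likely to fail**

1. Step 9 (Proposed new method). What may go wrong: closure through the CH2 terminus instead of the tin-bearing carbon (six-ring Prins mode), protodestannylation of the alkene before ring closure, or weak 2,4-cis selectivity. Fallback with known chemistry, forming the C–C and C–O bonds in separate events: setting out from 10, iododestannylation (I2, CH2Cl2, 0 °C) gives (S)-3-iodo-2-(2,4,5-trimethoxybenzyl)but-3-en-1-ol F1. Nozaki–Hiyama–Kishi coupling of F1 with 11 (CrCl2, NiCl2 cat., DMF, rt) gives (2R)-3-methylidene-2-(2,4,5-trimethoxybenzyl)-4-(3,4,5-trimethoxyphenyl)butane-1,4-diol F2 as both carbinol epimers. Acid-catalysed dehydrative etherification (camphorsulfonic acid cat., CH2Cl2, 0 °C) runs through the benzylic cation, should let both epimers settle in the 2,4-cis ring, and comes back to the route at 14.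

2. Step 8. What may go wrong: addition of the stannylcopper reagent with tin on the terminal carbon, favoured by the branch next to the alkyne, or reversal of the addition before protonation. Fallback through a vinyl halide: setting out from 9, Markovnikov bromoboration and protonolysis (B-bromo-9-BBN, CH2Cl2, 0 °C; AcOH) gives (S)-3-bromo-2-(2,4,5-trimethoxybenzyl)but-3-en-1-ol F3. Br/Li exchange (t-BuLi, THF, −78 °C) and quenching with Me3SnCl, with cleavage of the O–Sn bond on aqueous work-up, comes back to the route at 10.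

3. Step 5. What may go wrong: loss of acetate by β-elimination from aldehyde 7, or epimerisation at its α-carbon, during oxidation, handling and olefination. Fallback with a silyl ether in place of the ester and the other arm oxidised, setting out from 5:
   - Ac2O/pyridine gives 2-(2,4,5-trimethoxybenzyl)propane-1,3-diyl diacetate F4.
   - The same lipase in hydrolytic mode (phosphate buffer) frees the pro-R arm and gives (S)-3-hydroxy-2-(2,4,5-trimethoxybenzyl)propyl acetate F5.
   - TBSCl/imidazole gives (R)-3-[(tert-butyldimethylsilyl)oxy]-2-(2,4,5-trimethoxybenzyl)propyl acetate F6.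
   - K2CO3/MeOH gives (R)-3-[(tert-butyldimethylsilyl)oxy]-2-(2,4,5-trimethoxybenzyl)propan-1-ol F7.
   - Dess–Martin oxidation gives (S)-3-[(tert-butyldimethylsilyl)oxy]-2-(2,4,5-trimethoxybenzyl)propanal F8, which has no good β-leaving group.
   - Seyferth–Gilbert homologation with the Ohira–Bestmann reagent (K2CO3, MeOH) gives (R)-tert-butyldimethyl{[2-(2,4,5-trimethoxybenzyl)but-3-yn-1-yl]oxy}silane F9.
   - Bu4NF comes back to the route at 9.

Further compounds
F1 | step 9 | (S)-3-iodo-2-(2,4,5-trimethoxybenzyl)but-3-en-1-ol | COc1cc(OC)c(OC)cc1C[C@H](C(I)=C)CO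
F2 | step 9 | (2R)-3-methylidene-2-(2,4,5-trimethoxybenzyl)-4-(3,4,5-trimethoxyphenyl)butane-1,4-diol, both C4 epimers | COc1cc(OC)c(OC)cc1C[C@H](C(=C)C(O)c1cc(OC)c(OC)c(OC)c1)CO
F3 | step 8 | (S)-3-bromo-2-(2,4,5-trimethoxybenzyl)but-3-en-1-ol | COc1cc(OC)c(OC)cc1C[C@H](C(Br)=C)CO
F4 | step 5 | 2-(2,4,5-trimethoxybenzyl)propane-1,3-diyl diacetate | COc1cc(OC)c(OC)cc1CC(COC(C)=O)COC(C)=O
F5 | step 5 | (S)-3-hydroxy-2-(2,4,5-trimethoxybenzyl)propyl acetate | COc1cc(OC)c(OC)cc1C[C@@H](CO)COC(C)=O
F6 | step 5 | (R)-3-[(tert-butyldimethylsilyl)oxy]-2-(2,4,5-trimethoxybenzyl)propyl acetate | COc1cc(OC)c(OC)cc1C[C@@H](CO[Si](C)(C)C(C)(C)C)COC(C)=O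
F7 | step 5 | (R)-3-[(tert-butyldimethylsilyl)oxy]-2-(2,4,5-trimethoxybenzyl)propan-1-ol | COc1cc(OC)c(OC)cc1C[C@@H](CO[Si](C)(C)C(C)(C)C)CO
F8 | step 5 | (S)-3-[(tert-butyldimethylsilyl)oxy]-2-(2,4,5-trimethoxybenzyl)propanal | COc1cc(OC)c(OC)cc1C[C@@H](CO[Si](C)(C)C(C)(C)C)C=O
F9 | step 5 | (R)-tert-butyldimethyl{[2-(2,4,5-trimethoxybenzyl)but-3-yn-1-yl]oxy}silane | COc1cc(OC)c(OC)cc1C[C@@H](CO[Si](C)(C)C(C)(C)C)C#C
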